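**Remark on the chemistry:** (R)-2-methylbutanoic acid is assumed to be purchasable in high enantiomeric purity. The bridging methine carbon carries two identical aryl groups and is not a stereocentre. The constitutions of the key-step precursor 13 and product 17 map atom for atom onto the target and need no correction. The mechanism is completed by the rearomatising enolisation that lies between the sigmatropic shift and the hydrogen shift.

## Structural features

- The target is a dimeric acylphloroglucinol. Two 2,2-dimethylchromane-5,7-diol units, each a benzene ring fused to a dihydropyran ring, are joined through their C6 carbons by one sp3 methine carbon. That carbon also bears a 5-methylhexyl chain, so the bridge is a 6-methylheptane-1,1-diyl unit.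
- Each benzene ring is hexasubstituted: O1 on C8a, C4 on C4a, hydroxyls on C5 and C7, the methine on C6 and a 2-methylbutanoyl group on C8.
- The only stereocentres are the two α-carbons of the acyl groups, both (R). They are not adjacent; two arenes and the bridge separate them.
- Fragile features are:
  - the enolisable α-stereocentres next to the aryl ketones;
  - the electron-rich diarylmethine, which can be cleaved after ipso-protonation;
  - the oxidisable polyphenol;
  - the tertiary alkyl aryl ether of each pyran ring, which is sensitive to strong Lewis acids.
- The real difficulty is regiochemical and steric. Each phloroglucinol ring must receive three different carbon substituents, one of its three oxygens must be singled out as the pyran oxygen, and all of this happens twice around a tetra-ortho-substituted diarylmethine.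
- The key step exploits the fact that C8a, which carries O1, is para to C6. A ring that bears only the methine on carbon has a local mirror plane through C6 and the para oxygen. The two carbons ortho to that oxygen (the future C4a and C8) are then equivalent, so a Claisen shift from that oxygen can give only one chromene and leaves C8–H for the later acylation.

## Logic of the disconnections

**22 to 19 and 21.** The two C8–C(=O) bonds are cut, giving 19 and two equivalents of 21, which is made from 20. The acyl groups carry the only stereocentres and can be bought with the right configuration. C8 is the only unsubstituted carbon of each arene in 19, so the acylation has no regiochemical choice. The core becomes achiral. The forward step must not erode the α-configuration and must not cleave the diarylmethine under Lewis acid.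

**19 to 17 via 18.** No skeletal bond is cut. The C3–C4 single bonds are traced back to double bonds and the four hydroxyls to acetal ethers. 17 is the direct outcome of the pericyclic ring construction, and the acetal ethers are the same groups that steer the metalation early in the route. The forward step must hydrogenate before acid is added, and the cleaved acetal fragment must be trapped by methanol so that it does not attack C8.

**17 to 13 (key disconnection).** In each ring the C4a–C4 bond is cut and the pyran is opened to an aryl 1,1-dimethylpropargyl ether. Both pyran rings, with their gem-dimethyl carbons, then come from the four-carbon reagent 12 in a single thermal operation. The local symmetry of each arene in 13 makes the regiochemistry automatic. The forward step needs only heat, but it requires that each arene carry its propargyl group on the oxygen para to the methine and nowhere else.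

**13 to 11 and 12.** The two O–C(propargylic) bonds are cut. 11 has only the two para hydroxyls free, so the alkylation has no site-selectivity problem. The forward step is a substitution at a tertiary carbon, which calls for copper catalysis.

**11 to 10 to 9.** These are functional-group changes. The para oxygens are traced back to bulky silyl ethers and the methine C–H to a tertiary carbinol C–OH. The silyl ether is chosen over a benzyl ether for three reasons: it does not direct lithiation to its own ortho positions, it has no benzylic hydrogens for base to attack, and it comes off with fluoride while the acetals stay. The forward deoxygenation must tolerate four acetal ethers.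

**9 to 3 (as 6 and 7) and 5.** Both aryl–C(carbinol) bonds are cut. The bridging carbon is at the acid oxidation level in 5, and two identical aryl nucleophiles deliver both rings at once. The ring carbon between the two acetal oxygens of 3 is the one that lithiates, and that fixes the methine para to the silyloxy group. The second addition meets a hindered, enolisable ketone 8. This is why 6 is turned into the less basic 7.

**3 to 2 to 1, and 5 to 4.** These are protections and an esterification. The only non-selective event of the route, the statistical double acetalisation of 1, is placed at the first step, where material is cheapest.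

## Other disconnections considered

**Alternative 1:**
- **Cut.** Both benzene rings are removed. In each, the C5–C4a and C6–C7 bonds are cut. The methine, its side chain and C5/C6 of both rings come from 3-(5-methylhexyl)pentanedioyl dichloride A1. C4a, C7, C8, C8a and the complete pyran ring come from the silyl ketene acetal A2, {[1-methoxy-2-(6,6-dimethyl-5,6-dihydro-4H-pyran-2-yl)ethenyl]oxy}trimethylsilane.
- **Forward key step.** A1 acylates two molecules of A2 at the γ-carbon in a vinylogous Mukaiyama-type acylation. Two Dieckmann-type closures and enolisation would then give the tetraphenol A3, which is the same compound as 19.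
- **In favour.** No protecting group is needed and no statistical differentiation of phloroglucinol. The position of O1 relative to the methine is fixed by construction. The crowded diaryl carbinol and its deoxygenation are avoided. On protecting-group economy this plan is the better one.
- **Against.**
  - Glutaryl dichlorides with α-hydrogens cyclise easily to enol-lactone chlorides or form ketenes.
  - The dienolate must react at its γ-carbon and not at the α-carbon or at oxygen, twice on one molecule.
  - The tricarbonyl intermediates can close through oxygen to pyranones instead of through C6, which is a hindered carbon next to the branch point.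
  - Four C–C bonds must form selectively in one operation.
- **Comparison.** Structurally the two plans meet at 19 and share the last step and its risks, so they are equal in the end game. On paper the alternative may be slightly shorter. Mechanistically it rests on a twofold sequence of site-selective C-acylations with no close model. The chosen plan uses single-ring reactions that each have close models and lets symmetry decide the regiochemistry.

**Alternative 2:**
- **Cut.** The bond between each ketone carbon and its α-carbon is cut. This leads back to the dialdehyde A4, 6,6'-(6-methylheptane-1,1-diyl)bis[5,7-bis(methoxymethoxy)-2,2-dimethylchromane-8-carbaldehyde].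
- **Forward key step.** Both formyl groups of A4 undergo allylboration with (E)-crotylboronic acid pinacol ester A5 under a chiral BINOL-derived phosphoric acid. The closed chair transition state should give the anti bis(homoallylic alcohol) A6 with (R) configuration at both methyl-bearing carbons. Hydrogenation of the vinyl groups, oxidation of the carbinols and acetal removal would follow.
- **In favour.** The stereocentres are made by catalyst control, independent of a chiral-pool acid. No Lewis-acid acylation of a free tetraphenol is needed. A4 could be reached from 18 by lithiation at C8 and formylation, so the plan is compatible with the ring construction chosen here. On configurational safety during the C–C bond formation it is the better plan, since the allylboration itself cannot racemise.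
- **Against.**
  - The formyl groups of A4 are flanked by two oxygen substituents. They are electron-rich and hindered, which makes them poor electrophiles for this type of catalysis, and the acetal oxygens compete for the hydrogen bonds of the catalyst.
  - Two independent events mean that any slip gives an (R,S) diastereomer whose stereocentres are too remote for easy separation.
  - The carbinol stereocentres are made only to be destroyed.
  - The oxidation creates an enolisable α-branched ketone, so the vinyl groups must be saturated first.
- **Comparison.** Five steps would follow 18 (formylation, crotylation, hydrogenation, oxidation, deprotection) against two in the chosen plan, which buys the stereocentres ready-made. The alternative is more flexible in the choice of enantiomer. On ring construction the two plans are equal.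

**Alternative 3:**
- **Cut.** The C8a–O1 bond of each pyran ring is cut. This leads to the dibromo diol A7, in which each fully substituted arene carries bromine at the future C8a, a 3-hydroxy-3-methylbutyl chain at the future C4a and the (R)-2-methylbutanoyl group already in place.
- **Forward key step.** A palladium-catalysed intramolecular C–O coupling with a bulky binaphthyl-based dialkylphosphine and a carbonate base. Zerovalent palladium inserts into the C–Br bond, the tertiary alkoxide exchanges onto divalent palladium, and C–O reductive elimination closes each pyran ring. The product is A8, the tetrakis(methoxymethyl) ether of the target.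
- **In favour.** The bromide dictates the position of the ring oxygen. Tertiary alkoxides cannot undergo β-hydride elimination. Only acetal removal follows, so the finish is one step shorter than in the chosen plan, and on this point the alternative is better. No late electrophilic acylation is needed.
- **Against.**
  - Each arene of A7 needs six different substituents introduced one at a time, with no symmetry to help.
  - The bromide sits between a ketone and an alkyl chain on an electron-rich ring, so oxidative addition should be slow and reduction of the C–Br bond would compete.
  - Warm carbonate base next to an α-branched aryl ketone invites epimerisation through the enolate, and palladium enolate side reactions are possible.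
- **Comparison.** The chosen plan takes the aryl–O1 bond from phloroglucinol itself and forms the pyran rings without metal or base. The alternative makes the same bond at the most hindered position of a finished ring. The front end of the alternative would be distinctly longer and would put the stereocentres at risk for more steps.

Key step: step 8

## Route

Step 1
Reactants: 1 phloroglucinol (benzene-1,3,5-triol)
Product: 2 3,5-bis(methoxymethoxy)phenol
Conditions: MOMCl (2.1 equiv), i-Pr2NEt (2.5 equiv), CH2Cl2–DMF, 0 °C to rt; chromatography
Reagents that add atoms: chloromethyl methyl ether (MOMCl), COCCl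
Why: Williamson-type O-alkylation of a threefold symmetric triphenol; two equivalents should make the bis-ether the main component of a statistical mixture, and the mono- and tris-ethers are separable and can be recycled.

Step 2
Reactants: 2 3,5-bis(methoxymethoxy)phenol
Product: 3 [3,5-bis(methoxymethoxy)phenoxy]tri(propan-2-yl)silane
Conditions: TIPSCl (1.2 equiv), imidazole (2.5 equiv), DMF, rt
Reagents that add atoms: triisopropylsilyl chloride (TIPSCl), CC(C)[Si](Cl)(C(C)C)C(C)C
Why: Standard silylation of a phenol; the bulky silyl ether does not coordinate lithium, shields its own ortho positions, survives aryllithium and trifluoroacetic acid, and is later removed by fluoride without touching the acetals.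

Step 3
Reactants: 4 6-methylheptanoic acid
Product: 5 methyl 6-methylheptanoate
Conditions: MeOH, H2SO4 (cat.), reflux
Reagents that add atoms: methanol, CO
Why: Fischer esterification of an unhindered aliphatic acid, driven by excess methanol.

Step 4
Reactants: 3 [3,5-bis(methoxymethoxy)phenoxy]tri(propan-2-yl)silane; 5 methyl 6-methylheptanoate
Product: 9 1,1-bis{2,6-bis(methoxymethoxy)-4-[(triisopropylsilyl)oxy]phenyl}-6-methylheptan-1-ol, via aryllithium 6 (not isolated), via arylcerium dichloride 7 (not isolated), via aryl ketone 8 (not isolated)
Conditions: 3 (2.3 equiv), n-BuLi (2.3 equiv), THF, 0 °C; CeCl3 (2.4 equiv), THF, −78 °C; 5 (1.0 equiv), −78 to 0 °C; aq. NH4Cl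
Reagents that add atoms: none
Why: Directed ortho-metalation between the two acetal ethers gives 6, transmetalation gives the less basic organocerium reagent 7, and this adds twice to the ester through ketone 8 (organocerium addition to an ester); the cerium reagent should suppress enolisation of 8 so that the hindered second addition can win, and the carbinol carbon bears two identical aryl groups and is not stereogenic.

Step 5
Reactants: 9 1,1-bis{2,6-bis(methoxymethoxy)-4-[(triisopropylsilyl)oxy]phenyl}-6-methylheptan-1-ol
Product: 10 1,1-bis{2,6-bis(methoxymethoxy)-4-[(triisopropylsilyl)oxy]phenyl}-6-methylheptane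
Conditions: Et3SiH (4 equiv), TFA (2 equiv), CH2Cl2, −40 to 0 °C; aq. NaHCO3
Reagents that add atoms: none
Why: Ionic hydrogenation of a tertiary diaryl carbinol; six oxygen donors make ionisation easy with little acid at low temperature, hydride transfer from silicon is irreversible, and any alkene formed by dehydration re-enters through the same cation, while the aryl silyl ethers are inert and the short cold exposure should spare the acetals.

Step 6
Reactants: 10 1,1-bis{2,6-bis(methoxymethoxy)-4-[(triisopropylsilyl)oxy]phenyl}-6-methylheptane
Product: 11 4,4'-(6-methylheptane-1,1-diyl)bis[3,5-bis(methoxymethoxy)phenol]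
Conditions: TBAF (2.4 equiv), THF, 0 °C; aq. NH4Cl
Reagents that add atoms: none
Why: Fluoride cleavage of aryl silyl ethers, driven by the Si–F bond; acetal ethers are stable to fluoride and only the two para oxygens are freed.

Step 7
Reactants: 11 4,4'-(6-methylheptane-1,1-diyl)bis[3,5-bis(methoxymethoxy)phenol]; 12 3-chloro-3-methylbut-1-yne
Product: 13 1,1-bis[2,6-bis(methoxymethoxy)-4-(2-methylbut-3-yn-2-yloxy)phenyl]-6-methylheptane
Conditions: 12 (3 equiv), DBU (3 equiv), CuCl2·2H2O (1 mol %), MeCN, 0 °C
Reagents that add atoms: none
Why: Copper-catalysed O-propargylation of phenols with a tertiary propargylic chloride; the copper acetylide loses chloride to an electrophile that the phenoxide captures at the tertiary carbon, the two hydroxyls are unhindered, and the low temperature prevents premature rearrangement.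

Step 8
Reactants: 13 1,1-bis[2,6-bis(methoxymethoxy)-4-(2-methylbut-3-yn-2-yloxy)phenyl]-6-methylheptane
Product: 17 6,6'-(6-methylheptane-1,1-diyl)bis[5,7-bis(methoxymethoxy)-2,2-dimethyl-2H-chromene], via bis(allenyl dienone) 14 (not isolated), via bis(allenylphenol) 15 (not isolated), via bis(ortho-quinone methide) 16 (not isolated)
Conditions: o-xylene (degassed, 0.05 M), 140 °C, sealed tube
Reagents that add atoms: none
Why: Each aryl propargyl ether undergoes a thermal aromatic propargyl Claisen ([3,3]-sigmatropic) rearrangement in which the alkyne terminus bonds to an ortho carbon while the O–CMe2 bond breaks, giving the 6-allenylcyclohexa-2,4-dienone arms of 14. Enolisation restores the arene (15), a 1,5-shift of the phenolic hydrogen to the central allene carbon gives the ortho-quinone methide arms of 16, and a thermally allowed disrotatory oxa-6π electrocyclisation re-forms the O1–C2 bond. The closest known reaction type is the thermal conversion of aryl 1,1-dimethylpropargyl ethers into 2,2-dimethyl-2H-chromenes. Each pyran ring is closed by 6π electrocyclisation of a 1-oxatriene whose C4a–C4 bond was made in the sigmatropic step. No stereocentre is created, because the sp3 ring carbons of 14 are lost on enolisation and 17 is achiral. The step needs regiocontrol of the C–C bond and chromene rather than benzofuran formation: in each ring of 13 the two carbons ortho to the propargyloxy group are related by the local mirror plane through the methine-bearing carbon and both carry hydrogen, so either gives the same chromene with O1 para to the methine, and the base-free, metal-free thermal conditions favour the hydrogen shift and electrocyclisation over ionic 5-exo attack on the allene. The gem-dimethyl group and the two meta alkoxy groups should keep the temperature low enough for the acetals, and the two arms react independently (14 to 16 are drawn with both arms at the same stage).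

Step 9
Reactants: 17 6,6'-(6-methylheptane-1,1-diyl)bis[5,7-bis(methoxymethoxy)-2,2-dimethyl-2H-chromene]
Product: 19 6,6'-(6-methylheptane-1,1-diyl)bis(2,2-dimethylchromane-5,7-diol), via tetra-MOM bis-chromane 18 (not isolated)
Conditions: H2 (1 atm), 10% Pd/C, EtOAc–MeOH, rt; Ar purge, filtration; then HCl (1.25 M in MeOH), 40 °C, under Ar
Reagents that add atoms: none
Why: Catalytic hydrogenation of the cis-disubstituted styrene-type double bonds gives 18, and acid-catalysed acetal methanolysis then frees the four phenols; the large excess of methanol traps the methoxymethyl cation as dimethoxymethane so that it should not attack the free C8 position.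

Step 10
Reactants: 19 6,6'-(6-methylheptane-1,1-diyl)bis(2,2-dimethylchromane-5,7-diol); 20 (R)-2-methylbutanoic acid
Product: 22 (2R,2'R)-1,1'-[(6-methylheptane-1,1-diyl)bis(5,7-dihydroxy-2,2-dimethyl-3,4-dihydro-2H-chromene-6,8-diyl)]bis(2-methylbutan-1-one), via (R)-2-methylbutanoyl chloride 21 (not isolated)
Conditions: 20 (2.4 equiv), (COCl)2 (2.4 equiv), DMF (1 mol %), CH2Cl2, 0 °C to rt; solution added to 19, AlCl3 (6 equiv), CH2Cl2–PhNO2, 0 °C to rt; 1 M HCl work-up
Reagents that add atoms: none
Why: Friedel–Crafts C-acylation of a phloroglucinol-type arene at C8, the only free ring position, which lies between O1 and the C7 hydroxyl; both stereocentres come from 20 with no bond to the α-carbon made or broken, and base-free chloride formation and low temperature are chosen to keep the configuration.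

## Compound list

1 | phloroglucinol (benzene-1,3,5-triol) | Oc1cc(O)cc(O)c1 | starting material
2 | 3,5-bis(methoxymethoxy)phenol | COCOc1cc(O)cc(OCOC)c1 | intermediate
3 | [3,5-bis(methoxymethoxy)phenoxy]tri(propan-2-yl)silane | COCOc1cc(OCOC)cc(O[Si](C(C)C)(C(C)C)C(C)C)c1 | intermediate
4 | 6-methylheptanoic acid | CC(C)CCCCC(=O)O | starting material
5 | methyl 6-methylheptanoate | CC(C)CCCCC(=O)OC | intermediate
6 | {2,6-bis(methoxymethoxy)-4-[(triisopropylsilyl)oxy]phenyl}lithium (formed in situ, step 4) | [Li]c1c(OCOC)cc(O[Si](C(C)C)(C(C)C)C(C)C)cc1OCOC | intermediate
7 | dichloro{2,6-bis(methoxymethoxy)-4-[(triisopropylsilyl)oxy]phenyl}cerium, ArCeCl2 (formed in situ, step 4) | Cl[Ce](Cl)c1c(OCOC)cc(O[Si](C(C)C)(C(C)C)C(C)C)cc1OCOC | intermediate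
8 | 1-{2,6-bis(methoxymethoxy)-4-[(triisopropylsilyl)oxy]phenyl}-6-methylheptan-1-one (formed in situ, step 4) | CC(C)CCCCC(=O)c1c(OCOC)cc(O[Si](C(C)C)(C(C)C)C(C)C)cc1OCOC | intermediate
9 | 1,1-bis{2,6-bis(methoxymethoxy)-4-[(triisopropylsilyl)oxy]phenyl}-6-methylheptan-1-ol | CC(C)CCCCC(O)(c1c(OCOC)cc(O[Si](C(C)C)(C(C)C)C(C)C)cc1OCOC)c1c(OCOC)cc(O[Si](C(C)C)(C(C)C)C(C)C)cc1OCOC | intermediate
10 | 1,1-bis{2,6-bis(methoxymethoxy)-4-[(triisopropylsilyl)oxy]phenyl}-6-methylheptane | CC(C)CCCCC(c1c(OCOC)cc(O[Si](C(C)C)(C(C)C)C(C)C)cc1OCOC)c1c(OCOC)cc(O[Si](C(C)C)(C(C)C)C(C)C)cc1OCOC | intermediate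
11 | 4,4'-(6-methylheptane-1,1-diyl)bis[3,5-bis(methoxymethoxy)phenol] | CC(C)CCCCC(c1c(OCOC)cc(O)cc1OCOC)c1c(OCOC)cc(O)cc1OCOC | intermediate
12 | 3-chloro-3-methylbut-1-yne | CC(C)(Cl)C#C | starting material
13 | 1,1-bis[2,6-bis(methoxymethoxy)-4-(2-methylbut-3-yn-2-yloxy)phenyl]-6-methylheptane | CC(C)CCCCC(c1c(OCOC)cc(OC(C)(C)C#C)cc1OCOC)c1c(OCOC)cc(OC(C)(C)C#C)cc1OCOC | intermediate
14 | 4,4'-(6-methylheptane-1,1-diyl)bis[3,5-bis(methoxymethoxy)-6-(3-methylbuta-1,2-dien-1-yl)cyclohexa-2,4-dien-1-one] (formed in situ, step 8; sp3 ring carbons of either configuration) | CC(C)CCCCC(C1=C(OCOC)C(C=C=C(C)C)C(=O)C=C1OCOC)C1=C(OCOC)C(C=C=C(C)C)C(=O)C=C1OCOC | intermediate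
15 | 4,4'-(6-methylheptane-1,1-diyl)bis[3,5-bis(methoxymethoxy)-2-(3-methylbuta-1,2-dien-1-yl)phenol] (formed in situ, step 8) | CC(C)CCCCC(c1c(OCOC)c(C=C=C(C)C)c(O)cc1OCOC)c1c(OCOC)c(C=C=C(C)C)c(O)cc1OCOC | intermediate
16 | 4,4'-(6-methylheptane-1,1-diyl)bis[3,5-bis(methoxymethoxy)-6-(3-methylbut-2-en-1-ylidene)cyclohexa-2,4-dien-1-one] (formed in situ, step 8; exocyclic alkene geometry not specified) | CC(C)CCCCC(C1=C(OCOC)C(=CC=C(C)C)C(=O)C=C1OCOC)C1=C(OCOC)C(=CC=C(C)C)C(=O)C=C1OCOC | intermediate
17 | 6,6'-(6-methylheptane-1,1-diyl)bis[5,7-bis(methoxymethoxy)-2,2-dimethyl-2H-chromene] | CC(C)CCCCC(c1c(OCOC)c2C=CC(C)(C)Oc2cc1OCOC)c1c(OCOC)c2C=CC(C)(C)Oc2cc1OCOC | intermediate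
18 | 6,6'-(6-methylheptane-1,1-diyl)bis[5,7-bis(methoxymethoxy)-2,2-dimethylchromane] (formed in situ, step 9) | CC(C)CCCCC(c1c(OCOC)c2CCC(C)(C)Oc2cc1OCOC)c1c(OCOC)c2CCC(C)(C)Oc2cc1OCOC | intermediate
19 | 6,6'-(6-methylheptane-1,1-diyl)bis(2,2-dimethylchromane-5,7-diol) | CC(C)CCCCC(c1c(O)c2CCC(C)(C)Oc2cc1O)c1c(O)c2CCC(C)(C)Oc2cc1O | intermediate
20 | (R)-2-methylbutanoic acid | CC[C@@H](C)C(=O)O | starting material
21 | (R)-2-methylbutanoyl chloride (formed in situ, step 10) | CC[C@@H](C)C(=O)Cl | intermediate
22 | (2R,2'R)-1,1'-[(6-methylheptane-1,1-diyl)bis(5,7-dihydroxy-2,2-dimethyl-3,4-dihydro-2H-chromene-6,8-diyl)]bis(2-methylbutan-1-one) | CC[C@@H](C)C(=O)c1c(O)c(C(CCCCC(C)C)c2c(O)c3c(c(C(=O)[C@H](C)CC)c2O)OC(C)(C)CC3)c(O)c2c1OC(C)(C)CC2 | target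

## Step count and least certain steps

Total step count: 10. Longest linear sequence: 9 steps (steps 1, 2, 4, 5, 6, 7, 8, 9, 10); step 3 is a one-step side branch.

**Step 8 (key step).**
- What may go wrong: the second arm may rearrange incompletely in the crowded molecule. Traces of base or metal may divert the allenylphenol stage into ionic cyclisation to a benzofuran. The terminal alkynes may decompose thermally before the sigmatropic shift.
- Fallback: it sets out from 11 and comes back at 17. The two free phenols are condensed with 3-methylbut-2-enal in the presence of ethylenediammonium diacetate in toluene at 110 °C. Knoevenagel-type attack of an ortho carbon on the activated enal and loss of water lead to the same ortho-quinone methide arms, which close by oxa-6π electrocyclisation. The local symmetry of each ring again allows only one chromene. The C4a–C4 bond is made by electrophilic substitution and not by a sigmatropic shift. No compound outside the list is made (entry F0).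

**Step 4.**
- What may go wrong: the aryl metal may enolise ketone 8 and stall the sequence after one addition. The second addition to a carbonyl flanked by two ortho substituents may be slow for steric reasons. Metalation may be incomplete.
- Fallback: it sets out from 6 (generated from 3 as in step 4) and comes back at 9. Two equivalents of 6 are added to ethyl formate to give bis{2,6-bis(methoxymethoxy)-4-[(triisopropylsilyl)oxy]phenyl}methanol F1. MnO2 in CH2Cl2 oxidises this to the non-enolisable bis{2,6-bis(methoxymethoxy)-4-[(triisopropylsilyl)oxy]phenyl}methanone F2. (5-Methylhexyl)lithium F3, made from 1-bromo-5-methylhexane and t-BuLi, is then added to F2 to give 9. The small primary nucleophile now attacks a ketone that cannot enolise.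

**Step 5.**
- What may go wrong: the acetal ethers may be lost to acid. A neighbouring acetal oxygen may capture the benzylic cation and close a benzodioxine ring. Hydride transfer to a strongly stabilised, crowded cation may be slow, so that the reaction stops at the alkene.
- Fallback: it sets out from 9 and comes back at 10. The carbinol is dehydrated under non-acidic conditions with methyl N-(triethylammoniumsulfonyl)carbamate in toluene at 50 °C to 1,1-bis{2,6-bis(methoxymethoxy)-4-[(triisopropylsilyl)oxy]phenyl}-6-methylhept-1-ene F4. Its trisubstituted double bond is then hydrogenated (H2, 4 atm, Pd(OH)2/C, EtOAc with a little Et3N) to give 10. No long-lived cation is exposed to the acetals.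

**Step 10.**
- What may go wrong: the α-configuration may erode through ketene formation from the acyl chloride or acylium ion. The diarylmethine may be cleaved after ipso-protonation. The Lewis acid may open the pyran ether. The second acylation may be incomplete.
- Fallback: it sets out from 18 (isolated after the hydrogenation stage of step 9, before acid is added) and comes back at 22.
  - 20 is converted with 1,1'-carbonyldiimidazole and N,O-dimethylhydroxylamine hydrochloride into (R)-N-methoxy-N,2-dimethylbutanamide F5.
  - 18 is lithiated at the only aromatic C–H of each ring (n-BuLi, TMEDA, THF, 0 °C; directed by O1 and the C7 acetal) to the 8,8'-dilithio derivative of 18 F6.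
  - F6 is acylated with F5 to give the tetrakis(methoxymethyl) ether of 22 F7, which has the same structure as A8.
  - Methanolic HCl at rt removes the acetals to give 22.
  - In this order the ketone is formed through a stable tetrahedral adduct without Lewis acid, and acid meets only an acylated, deactivated ring with no free position. The same detour therefore also removes the risk that acetal cleavage in step 9 attacks the unacylated arene.

## Further compounds

F0 | step 8 | none | none
F1 | step 4 | bis{2,6-bis(methoxymethoxy)-4-[(triisopropylsilyl)oxy]phenyl}methanol | OC(c1c(OCOC)cc(O[Si](C(C)C)(C(C)C)C(C)C)cc1OCOC)c1c(OCOC)cc(O[Si](C(C)C)(C(C)C)C(C)C)cc1OCOC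
F2 | step 4 | bis{2,6-bis(methoxymethoxy)-4-[(triisopropylsilyl)oxy]phenyl}methanone | O=C(c1c(OCOC)cc(O[Si](C(C)C)(C(C)C)C(C)C)cc1OCOC)c1c(OCOC)cc(O[Si](C(C)C)(C(C)C)C(C)C)cc1OCOC
F3 | step 4 | (5-methylhexyl)lithium | [Li]CCCCC(C)C
F4 | step 5 | 1,1-bis{2,6-bis(methoxymethoxy)-4-[(triisopropylsilyl)oxy]phenyl}-6-methylhept-1-ene | CC(C)CCCC=C(c1c(OCOC)cc(O[Si](C(C)C)(C(C)C)C(C)C)cc1OCOC)c1c(OCOC)cc(O[Si](C(C)C)(C(C)C)C(C)C)cc1OCOC
F5 | step 10 | (R)-N-methoxy-N,2-dimethylbutanamide | CC[C@@H](C)C(=O)N(C)OC
F6 | step 10 | 8,8'-dilithio derivative of 18: [(6-methylheptane-1,1-diyl)bis(5,7-bis(methoxymethoxy)-2,2-dimethylchromane-6,8-diyl)]dilithium | CC(C)CCCCC(c1c(OCOC)c2CCC(C)(C)Oc2c([Li])c1OCOC)c1c(OCOC)c2CCC(C)(C)Oc2c([Li])c1OCOC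
F7 | step 10 | tetrakis(methoxymethyl) ether of 22: (2R,2'R)-1,1'-[(6-methylheptane-1,1-diyl)bis(5,7-bis(methoxymethoxy)-2,2-dimethylchromane-6,8-diyl)]bis(2-methylbutan-1-one) | CC(C)CCCCC(c1c(OCOC)c2CCC(C)(C)Oc2c(C(=O)[C@H](C)CC)c1OCOC)c1c(OCOC)c2CCC(C)(C)Oc2c(C(=O)[C@H](C)CC)c1OCOC
A1 | alternative 1 | 3-(5-methylhexyl)pentanedioyl dichloride | O=C(Cl)CC(CCCCC(C)C)CC(=O)Cl
A2 | alternative 1 | {[1-methoxy-2-(6,6-dimethyl-5,6-dihydro-4H-pyran-2-yl)ethenyl]oxy}trimethylsilane | COC(O[Si](C)(C)C)=CC1=CCCC(C)(C)O1
A3 | alternative 1 | 6,6'-(6-methylheptane-1,1-diyl)bis(2,2-dimethylchromane-5,7-diol) (identical with 19) | CC(C)CCCCC(c1c(O)cc2OC(C)(C)CCc2c1O)c1c(O)cc2OC(C)(C)CCc2c1O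
A4 | alternative 2 | 6,6'-(6-methylheptane-1,1-diyl)bis[5,7-bis(methoxymethoxy)-2,2-dimethylchromane-8-carbaldehyde] | CC(C)CCCCC(c1c(OCOC)c2CCC(C)(C)Oc2c(C=O)c1OCOC)c1c(OCOC)c2CCC(C)(C)Oc2c(C=O)c1OCOC
A5 | alternative 2 | (E)-crotylboronic acid pinacol ester | C/C=C/CB1OC(C)(C)C(C)(C)O1
A6 | alternative 2 | (1R,2R,1'R,2'R)-1,1'-[(6-methylheptane-1,1-diyl)bis(5,7-bis(methoxymethoxy)-2,2-dimethylchromane-6,8-diyl)]bis(2-methylbut-3-en-1-ol) | C=C[C@@H](C)[C@@H](O)c1c(OCOC)c(C(CCCCC(C)C)c2c(OCOC)c3c(c([C@H](O)[C@H](C)C=C)c2OCOC)OC(C)(C)CC3)c(OCOC)c2c1OC(C)(C)CC2
A7 | alternative 3 | (2R,2'R)-1,1'-{(6-methylheptane-1,1-diyl)bis[2-bromo-3-(3-hydroxy-3-methylbutyl)-4,6-bis(methoxymethoxy)-5,1-phenylene]}bis(2-methylbutan-1-one) | CC(C)CCCCC(c1c(OCOC)c(CCC(C)(C)O)c(Br)c(C(=O)[C@H](C)CC)c1OCOC)c1c(OCOC)c(CCC(C)(C)O)c(Br)c(C(=O)[C@H](C)CC)c1OCOC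
A8 | alternative 3 | tetrakis(methoxymethyl) ether of the target: (2R,2'R)-1,1'-[(6-methylheptane-1,1-diyl)bis(5,7-bis(methoxymethoxy)-2,2-dimethylchromane-6,8-diyl)]bis(2-methylbutan-1-one) | CC(C)CCCCC(c1c(OCOC)c2CCC(C)(C)Oc2c(C(=O)[C@H](C)CC)c1OCOC)c1c(OCOC)c2CCC(C)(C)Oc2c(C(=O)[C@H](C)CC)c1OCOC
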